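## Analysis of the target

- **Skeleton.** The target is a flavan (2-arylchroman). Ring A is a 5,7-dihydroxylated benzene fused to ring C, the dihydropyran O1–C2–C3–C4–C4a–C8a. Ring B (3-hydroxy-4-methoxyphenyl) sits on C2, and a 3,4,5-trihydroxybenzoyl (galloyl) ester sits on O3.
- **Stereocenters.** There are only two, C2 (R) and C3 (R), adjacent and cis. This is the less stable relative configuration (aryl equatorial, ester axial). C4 is an unsubstituted CH2.
- **Sensitive groups.** C2 is a benzylic aryl ether whose ionisation or ring opening is helped by the para-methoxy group of ring B, so it epimerises under base, heat or strong acid. The ester is base-labile. The free polyphenols are air-sensitive. Ring A is a strong carbon nucleophile at C6 and C8.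
- **Methylation pattern.** One oxygen out of seven (O4') is methylated. This has to come from a building block, not from a late selective methylation.
- **What makes it hard.** The difficulty is not size but the cis-2,3 pair in the right absolute sense with an acyl group on the hindered axial oxygen. Routes that dihydroxylate an E-olefin arrive at trans and must set C3 twice.
- **The feature that invites the chosen move.** C4 is a bare CH2 on a carbon (C4a) ortho to the phenolic O1. O3 is acylated in the target itself. C2 carries an aryl group with a para-methoxy donor. The bonds O1–C2 and C3–C4 are therefore the two sigma bonds of a hetero-Diels–Alder adduct between an ortho-quinone methide of ring A and a Z-enol gallate of ring B.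

## Retrosynthetic reasoning

**11 back to 10 (protecting groups and blocking atoms).** The last step removes six benzyl ethers and two C–Br bonds in one hydrogenolysis, so 11 comes from 10. Benzyl is chosen because neither the ester nor C2 tolerates basic deprotection. The bromine atoms at C6 and C8 are not in the target. They are there only to protect ring A during the key step and leave in the same final operation.

**10 back to 4 and 8 (O1–C2 and C3–C4, key disconnection).** Ring C is cut across O1–C2 and C3–C4, the same cut as the retro-Diels–Alder fragmentation seen in mass spectra of flavan-3-ols. This gives methide 9 (from salicyl alcohol 4 by dehydration) and Z-enol ester 8.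
- The ring, both stereocenters and the ester are delivered together from two flat, achiral pieces.
- The cis relationship is stored in the Z geometry of 8. The absolute configuration is the only thing the catalyst has to add.
- The gallate is carried in on the dienophile, so no late acylation of an axial alcohol is needed.
- The para-methoxy group of ring B directs O1 to C2 and C4 to C3.
- The forward reaction has to beat Friedel–Crafts attack of ring A on 9. This is why 4 carries bromine at both free ring positions.

**8 back to 6 and 7 (C3–O bond).** The enol ester C–O bond is cut to terminal alkyne 6 and acid 7. A ruthenium vinylidene addition gives anti-Markovnikov, Z-selective hydro-acyloxylation, so the olefin geometry is set in the step that joins ring B to the gallate.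

**6 back to 5.** The alkyne carbon that becomes C3 is added to aldehyde 5 by a one-carbon homologation. Compound 5 already holds the 4'-OMe / 3'-O pattern.

**4 back to 3, 2 and 1.** The CH2OH group of 4 (the future C4) is the formyl carbon of 1 after reduction. Before that, the two free ring positions are brominated (3) and two of the three phenols are benzylated (2). The hydroxyl hydrogen-bonded to the formyl group is left free to become O1.

## Alternatives that were turned down

**Alternative 1:** the textbook route.
- Disconnection: C4a–C4 first, then O1–C2.
- Forward: Friedel–Crafts allylation of a ring A phenol with a ring B cinnamyl cation gives the (E)-1,3-diarylpropene A1. Asymmetric dihydroxylation sets C2 and C3. An orthoester-mediated cyclisation closes O1–C2 with inversion to the 2,3-trans alcohol A2. An oxidation and a hydride reduction invert C3 to the cis alcohol A3, which is acylated and deprotected.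
- Why turned down: syn-dihydroxylation of an E-olefin followed by invertive closure can only give trans. C3 is therefore set, erased as a ketone (next to an epimerisable C2) and set again. The phenol needs a temporary silyl group for the dihydroxylation. The gallate goes on last at a hindered axial alcohol. This costs about ten linear steps with one bond per step. It is also the route most chemists would draw first.

**Alternative 2:** biomimetic flavylium reduction.
- Disconnection: both C–H bonds at C2 and C3 (and C4–H).
- Forward: acid condensation of 1 with the α-acyloxy ketone A5 gives the 3-galloyloxyflavylium salt A4. An asymmetric hydrogenation (hydride to C4, then syn addition across C2=C3) would give the cis product.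
- Why turned down: the catalyst would have to set both centres on a flat cation with no substrate geometry to help. The intermediate C2=C3 bond is a tetrasubstituted, electron-rich enol ester. Its vinylic C3–O bond and benzylic C2–O1 bond are open to hydrogenolysis. A4 with free phenols equilibrates in protic media between flavylium, quinoidal, hemiketal and chalcone forms, and its ester must survive hot acid. Two uncertain steps would follow each other, and heterogeneous hydrogenation as a rescue gives only the racemate.

**Alternative 3:** carbenoid O–H insertion, then reduction.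
- Disconnection: O1–C2.
- Forward: diazoketone A6 with Rh2(OAc)4 closes ring C by intramolecular O–H insertion to the racemic flavan-3-one A7. A transfer hydrogenation under dynamic kinetic resolution gives A3, which is acylated.
- Why turned down: the ring closure sets no stereocenter. A6 needs a 1,3-diarylacetone and a diazo transfer that must choose between two benzylic CH2 groups. The electron-rich ring A and the benzyl ethers compete for the carbenoid (arene addition, C–H insertion). The ester is again attached afterwards. The route would be at least two steps longer than the one chosen. Only its closing reduction is kept, as the repair for the key step.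

Key step: step 6

Assumption: the sense of induction of the chiral acid in step 6 cannot be predicted with confidence for a methide without a C4 substituent. The route is written for the enantiomer of the acid that gives the drawn configuration. Compounds 1, 5 and 7 are taken as commercial.

## Route

Step 1
Reactants: 1 2,4,6-trihydroxybenzaldehyde
Product: 2 2,4-bis(benzyloxy)-6-hydroxybenzaldehyde
Conditions: BnBr (2.1 equiv), K2CO3 (2.2 equiv), DMF, 0 °C to rt
Reagents that add atoms: benzyl bromide, BrCc1ccccc1
Why: Williamson etherification; the para hydroxyl and one ortho hydroxyl react, while the remaining ortho hydroxyl is hydrogen-bonded to the formyl group and is the least nucleophilic, so two equivalents should stop at the bis-ether.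

Step 2
Reactants: 2 2,4-bis(benzyloxy)-6-hydroxybenzaldehyde
Product: 3 2,4-bis(benzyloxy)-3,5-dibromo-6-hydroxybenzaldehyde
Conditions: NBS (2.1 equiv), CH2Cl2, 0 °C to rt, dark
Reagents that add atoms: N-bromosuccinimide, O=C1CCC(=O)N1Br
Why: Electrophilic aromatic bromination; the two free ring positions are each activated by three oxygen donors and are the only sites available. The bromine atoms are blocking groups for the key step and are not in the target.

Step 3
Reactants: 3 2,4-bis(benzyloxy)-3,5-dibromo-6-hydroxybenzaldehyde
Product: 4 3,5-bis(benzyloxy)-2,4-dibromo-6-(hydroxymethyl)phenol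
Conditions: NaBH4 (1.2 equiv), THF/MeOH, −20 to 0 °C; pH 7 buffer work-up; used without storage
Reagents that add atoms: none
Why: Borohydride reduction of the aldehyde; low temperature and a neutral work-up keep the salicyl alcohol from ionising to the methide, which would lead to over-reduction or self-condensation.

Step 4
Reactants: 5 3-(benzyloxy)-4-methoxybenzaldehyde
Product: 6 2-(benzyloxy)-4-ethynyl-1-methoxybenzene
Conditions: dimethyl (1-diazo-2-oxopropyl)phosphonate (1.3 equiv), K2CO3 (2 equiv), MeOH/THF, 0 °C to rt
Reagents that add atoms: dimethyl (1-diazo-2-oxopropyl)phosphonate, COP(=O)(OC)C(=[N+]=[N-])C(C)=O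
Why: Ohira–Bestmann (Seyferth–Gilbert) homologation of an aryl aldehyde to the terminal alkyne; the mild carbonate conditions leave the benzyl and methyl ethers untouched.

Step 5
Reactants: 6 2-(benzyloxy)-4-ethynyl-1-methoxybenzene; 7 3,4,5-tris(benzyloxy)benzoic acid
Product: 8 (Z)-2-[3-(benzyloxy)-4-methoxyphenyl]ethenyl 3,4,5-tris(benzyloxy)benzoate
Conditions: Ru(η3-CH2C(CH3)CH2)2(Ph2P(CH2)4PPh2) (2 mol %), toluene, 65 °C, argon
Reagents that add atoms: none
Why: Ruthenium-catalysed anti-Markovnikov hydro-acyloxylation of a terminal alkyne; the carboxylate attacks the α-carbon of a ruthenium vinylidene and protonolysis of the alkenyl–ruthenium bond gives the Z-enol ester. This fixes the olefin geometry that later becomes the cis-2,3 relationship.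

Step 6
Reactants: 4 3,5-bis(benzyloxy)-2,4-dibromo-6-(hydroxymethyl)phenol; 8 (Z)-2-[3-(benzyloxy)-4-methoxyphenyl]ethenyl 3,4,5-tris(benzyloxy)benzoate
Product: 10 (2R,3R)-5,7-bis(benzyloxy)-2-[3-(benzyloxy)-4-methoxyphenyl]-6,8-dibromochroman-3-yl 3,4,5-tris(benzyloxy)benzoate, via ortho-quinone methide 9 (not isolated)
Conditions: 4 (1.5 equiv, slow addition), 3,3'-bis(2,4,6-triisopropylphenyl)-1,1'-binaphthyl-2,2'-diyl N-triflylphosphoramide (10 mol %, enantiomer as required for the 2R,3R adduct), 5 Å MS, toluene, −20 °C to rt
Reagents that add atoms: none
Why: Proposed new method: the chiral acid ionises the benzylic alcohol of 4 to methide 9, which stays hydrogen-bonded or ion-paired to the chiral phosphoramide anion and reacts as an electron-poor oxa-diene (O=C8a–C4a=C4) with the electron-rich Z-olefin of 8 in an inverse-demand hetero-Diels–Alder reaction; the closest known reaction type is the N-triflylphosphoramide-catalysed enantioselective [4+2] cycloaddition of in situ generated ortho-quinone methides with styrenes, known for methides that carry an aryl group on the methylene carbon but not for an unsubstituted methide or a β-acyloxystyrene. Ring C is closed by this asynchronous [4+2] cycloaddition, with C4–C3 bond formation ahead of O1–C2. Regiochemistry follows from charge stabilisation: the developing positive charge sits on the carbon bearing ring B, whose para-methoxy group is a far better donor than the acyloxy group, so C4 bonds to the ester-bearing carbon and O1 to the benzylic carbon. The cis relationship of C2 and C3 is controlled by the Z geometry of 8, transferred suprafacially, and because C4 carries no substituent the endo or exo approach does not affect the relative configuration. The absolute configuration (2R,3R) is controlled by the catalyst, which must direct 9 to the olefin face that is Re at the aryl-bearing carbon. Chemoselectivity is secured by the two bromine atoms, which block the only nucleophilic positions of ring A (C6 and C8) in 4, 9 and 10 and so remove the Friedel–Crafts oligomerisation that would be expected to outrun cycloaddition on a 1,3,5-trioxygenated ring. Slow addition of 4 keeps the concentration of 9 low against dimerisation, and the mildest acid that still ionises 4 is used so that the Z-olefin does not isomerise and the adduct does not reopen at C2.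

Step 7
Reactants: 10 (2R,3R)-5,7-bis(benzyloxy)-2-[3-(benzyloxy)-4-methoxyphenyl]-6,8-dibromochroman-3-yl 3,4,5-tris(benzyloxy)benzoate
Product: 11 4'-O-methylepicatechin-3-O-gallate, (2R,3R)-5,7-dihydroxy-2-(3-hydroxy-4-methoxyphenyl)chroman-3-yl 3,4,5-trihydroxybenzoate
Conditions: H2 (1 atm), Pd(OH)2/C, NaOAc (2.5 equiv), THF/MeOH, rt
Reagents that add atoms: none
Why: Hydrogenolysis of the six benzyl ethers and hydrodebromination of the two aryl bromides over palladium in one operation, with acetate buffering the hydrogen bromide; the ester, the C2–O1 bond and both stereocenters should be left untouched, as in standard end-games for benzylated flavan-3-ol gallates.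

## Compound list

1 | 2,4,6-trihydroxybenzaldehyde | O=Cc1c(O)cc(O)cc1O | starting material
2 | 2,4-bis(benzyloxy)-6-hydroxybenzaldehyde | O=Cc1c(O)cc(OCc2ccccc2)cc1OCc1ccccc1 | intermediate
3 | 2,4-bis(benzyloxy)-3,5-dibromo-6-hydroxybenzaldehyde | O=Cc1c(O)c(Br)c(OCc2ccccc2)c(Br)c1OCc1ccccc1 | intermediate
4 | 3,5-bis(benzyloxy)-2,4-dibromo-6-(hydroxymethyl)phenol | OCc1c(O)c(Br)c(OCc2ccccc2)c(Br)c1OCc1ccccc1 | intermediate
5 | 3-(benzyloxy)-4-methoxybenzaldehyde | COc1ccc(C=O)cc1OCc1ccccc1 | starting material
6 | 2-(benzyloxy)-4-ethynyl-1-methoxybenzene | COc1ccc(C#C)cc1OCc1ccccc1 | intermediate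
7 | 3,4,5-tris(benzyloxy)benzoic acid | OC(=O)c1cc(OCc2ccccc2)c(OCc2ccccc2)c(OCc2ccccc2)c1 | starting material
8 | (Z)-2-[3-(benzyloxy)-4-methoxyphenyl]ethenyl 3,4,5-tris(benzyloxy)benzoate | COc1ccc(/C=C\OC(=O)c2cc(OCc3ccccc3)c(OCc3ccccc3)c(OCc3ccccc3)c2)cc1OCc1ccccc1 | intermediate
9 | 3,5-bis(benzyloxy)-2,4-dibromo-6-methylidenecyclohexa-2,4-dien-1-one (ortho-quinone methide) | C=C1C(=O)C(Br)=C(OCc2ccccc2)C(Br)=C1OCc1ccccc1 | intermediate (not isolated)
10 | (2R,3R)-5,7-bis(benzyloxy)-2-[3-(benzyloxy)-4-methoxyphenyl]-6,8-dibromochroman-3-yl 3,4,5-tris(benzyloxy)benzoate | COc1ccc([C@H]2Oc3c(Br)c(OCc4ccccc4)c(Br)c(OCc4ccccc4)c3C[C@H]2OC(=O)c2cc(OCc3ccccc3)c(OCc3ccccc3)c(OCc3ccccc3)c2)cc1OCc1ccccc1 | intermediate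
11 | 4'-O-methylepicatechin-3-O-gallate, (2R,3R)-5,7-dihydroxy-2-(3-hydroxy-4-methoxyphenyl)chroman-3-yl 3,4,5-trihydroxybenzoate | COc1ccc([C@H]2Oc3cc(O)cc(O)c3C[C@H]2OC(=O)c2cc(O)c(O)c(O)c2)cc1O | target

## Step count and risk

Total step count: 7. Longest linear sequence: 5 steps (steps 1, 2, 3, 6, 7). The ring B / gallate branch is steps 4, 5, 6, 7.

**Step 6 (key step, proposed new method).**
- What may go wrong:
  - Weak enantiofacial discrimination. The acid activates the methide at one point only, and with no C4 substituent the catalyst must couple the face of the bound methide with the placement of the aryl and ester groups.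
  - Erosion of the cis relationship. This can happen by a stepwise path with rotation about C2–C3 in a benzylic cation, by acid-induced Z to E isomerisation of 8 (the twisted Z-olefin is the less reactive isomer, so any E isomer formed would be consumed preferentially), or by acid reopening of the adduct at C2.
  - Self-trapping of the methide (dimerisation, ether formation) instead of cycloaddition.
- Fallback (known chemistry), setting out from 4 and 8 and coming back at 10. It funnels every stereoisomer of the adduct into the right one. The cycloaddition is run with an achiral acid (diphenyl phosphate, toluene, rt to 60 °C) with no stereocontrol asked of it. This should give 5,7-bis(benzyloxy)-2-[3-(benzyloxy)-4-methoxyphenyl]-6,8-dibromochroman-3-yl 3,4,5-tris(benzyloxy)benzoate as a stereoisomer mixture F1. Methanolysis (K2CO3, MeOH/THF) frees the stereoisomeric 6,8-dibromochroman-3-ols F2. Dess–Martin periodinane merges them into the single racemic 6,8-dibromoflavan-3-one F3, whose C2 is enolisable. Transfer hydrogenation under dynamic kinetic resolution follows (RuCl(p-cymene)[TsNCH(Ph)CH(Ph)NH2] in the enantiomeric form that leads to the 3R carbinol, HCO2H/Et3N). Hydride should arrive anti to the C2 aryl group of the faster-reacting enantiomer, as in cis-selective reductions of α-aryl cyclic ketones, to give the (2R,3R)-6,8-dibromochroman-3-ol F4. Esterification with 7 (EDC·HCl, DMAP, CH2Cl2) returns 10.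

**Step 5.**
- What may go wrong: competing Markovnikov addition, partial formation of the E isomer, or catalyst-mediated dimerisation of the electron-rich arylalkyne. The bulky acid 7 slows the desired addition.
- Fallback, setting out from 6 and coming back at 8. Rhodium-catalysed trans-hydroboration of 6 with pinacolborane ([RhCl(1,5-cyclooctadiene)]2, P(iPr)3, Et3N, cyclohexane, rt) gives the (Z)-alkenyl pinacolboronate F5. Copper-mediated oxidative coupling of F5 with 7 (Cu(OAc)2, Et3N, 4 Å MS, air, CH2Cl2) then forms the enol ester C–O bond with retention of olefin geometry.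

**Step 3.**
- What may go wrong: premature ionisation of the product to the methide during reduction or work-up, leading to over-reduction to the methyl compound or to self-condensation on concentration.
- Fallback, setting out from 3 and coming back at 4. The phenol is masked first (TBSOTf, 2,6-lutidine, CH2Cl2) to give 2,4-bis(benzyloxy)-3,5-dibromo-6-[(tert-butyldimethylsilyl)oxy]benzaldehyde F6. Reduction (NaBH4, THF/MeOH) gives the silyl-protected benzylic alcohol F7, which cannot form a methide and can be stored. Buffered desilylation (TBAF, AcOH, THF, 0 °C) directly before step 6 releases 4.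

**Step 7.**
- What may go wrong: incomplete removal of the two hindered aryl bromides, poisoning of the catalyst by bromide, or base-assisted epimerisation at C2 and ester solvolysis of the free polyphenol during a prolonged reaction.
- Fallback, setting out from 10 and coming back at 11. The two events are separated. Radical hydrodebromination (Bu3SnH, AIBN, toluene, 80 °C) gives the bromine-free hexabenzyl ether F8. Base-free hydrogenolysis (H2, Pd(OH)2/C, THF/MeOH, rt) then gives 11.

## Further compounds

F1 | step 6 | 5,7-bis(benzyloxy)-2-[3-(benzyloxy)-4-methoxyphenyl]-6,8-dibromochroman-3-yl 3,4,5-tris(benzyloxy)benzoate, mixture of stereoisomers (C2 and C3 undefined) | COc1ccc(C2Oc3c(Br)c(OCc4ccccc4)c(Br)c(OCc4ccccc4)c3CC2OC(=O)c2cc(OCc3ccccc3)c(OCc3ccccc3)c(OCc3ccccc3)c2)cc1OCc1ccccc1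
F2 | step 6 | 5,7-bis(benzyloxy)-2-[3-(benzyloxy)-4-methoxyphenyl]-6,8-dibromochroman-3-ol, mixture of stereoisomers (C2 and C3 undefined) | COc1ccc(C2Oc3c(Br)c(OCc4ccccc4)c(Br)c(OCc4ccccc4)c3CC2O)cc1OCc1ccccc1
F3 | step 6 | 5,7-bis(benzyloxy)-2-[3-(benzyloxy)-4-methoxyphenyl]-6,8-dibromochroman-3-one, racemic (C2 labile) | COc1ccc(C2Oc3c(Br)c(OCc4ccccc4)c(Br)c(OCc4ccccc4)c3CC2=O)cc1OCc1ccccc1
F4 | step 6 | (2R,3R)-5,7-bis(benzyloxy)-2-[3-(benzyloxy)-4-methoxyphenyl]-6,8-dibromochroman-3-ol | COc1ccc([C@H]2Oc3c(Br)c(OCc4ccccc4)c(Br)c(OCc4ccccc4)c3C[C@H]2O)cc1OCc1ccccc1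
F5 | step 5 | 2-{(Z)-2-[3-(benzyloxy)-4-methoxyphenyl]ethenyl}-4,4,5,5-tetramethyl-1,3,2-dioxaborolane | COc1ccc(/C=C\B2OC(C)(C)C(C)(C)O2)cc1OCc1ccccc1
F6 | step 3 | 2,4-bis(benzyloxy)-3,5-dibromo-6-[(tert-butyldimethylsilyl)oxy]benzaldehyde | O=Cc1c(O[Si](C)(C)C(C)(C)C)c(Br)c(OCc2ccccc2)c(Br)c1OCc1ccccc1
F7 | step 3 | {2,4-bis(benzyloxy)-3,5-dibromo-6-[(tert-butyldimethylsilyl)oxy]phenyl}methanol | OCc1c(O[Si](C)(C)C(C)(C)C)c(Br)c(OCc2ccccc2)c(Br)c1OCc1ccccc1
F8 | step 7 | (2R,3R)-5,7-bis(benzyloxy)-2-[3-(benzyloxy)-4-methoxyphenyl]chroman-3-yl 3,4,5-tris(benzyloxy)benzoate | COc1ccc([C@H]2Oc3cc(OCc4ccccc4)cc(OCc4ccccc4)c3C[C@H]2OC(=O)c2cc(OCc3ccccc3)c(OCc3ccccc3)c(OCc3ccccc3)c2)cc1OCc1ccccc1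
A1 | alternative 1 | (E)-3,5-bis(benzyloxy)-2-{3-[3-(benzyloxy)-4-methoxyphenyl]prop-2-en-1-yl}phenol | COc1ccc(/C=C/Cc2c(O)cc(OCc3ccccc3)cc2OCc2ccccc2)cc1OCc1ccccc1
A2 | alternative 1 | (2R,3S)-5,7-bis(benzyloxy)-2-[3-(benzyloxy)-4-methoxyphenyl]chroman-3-ol | COc1ccc([C@H]2Oc3cc(OCc4ccccc4)cc(OCc4ccccc4)c3C[C@@H]2O)cc1OCc1ccccc1
A3 | alternative 1 | (2R,3R)-5,7-bis(benzyloxy)-2-[3-(benzyloxy)-4-methoxyphenyl]chroman-3-ol | COc1ccc([C@H]2Oc3cc(OCc4ccccc4)cc(OCc4ccccc4)c3C[C@H]2O)cc1OCc1ccccc1
A4 | alternative 2 | 5,7-dihydroxy-2-(3-hydroxy-4-methoxyphenyl)-3-[(3,4,5-trihydroxybenzoyl)oxy]chromenylium chloride | COc1ccc(-c2[o+]c3cc(O)cc(O)c3cc2OC(=O)c2cc(O)c(O)c(O)c2)cc1O.[Cl-]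
A5 | alternative 2 | 2-(3-hydroxy-4-methoxyphenyl)-2-oxoethyl 3,4,5-trihydroxybenzoate | COc1ccc(C(=O)COC(=O)c2cc(O)c(O)c(O)c2)cc1O
A6 | alternative 3 | 1-[3-(benzyloxy)-4-methoxyphenyl]-3-[2,4-bis(benzyloxy)-6-hydroxyphenyl]-1-diazopropan-2-one | COc1ccc(C(=[N+]=[N-])C(=O)Cc2c(O)cc(OCc3ccccc3)cc2OCc2ccccc2)cc1OCc1ccccc1
A7 | alternative 3 | 5,7-bis(benzyloxy)-2-[3-(benzyloxy)-4-methoxyphenyl]chroman-3-one, racemic | COc1ccc(C2Oc3cc(OCc4ccccc4)cc(OCc4ccccc4)c3CC2=O)cc1OCc1ccccc1
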